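**Plan**

- Retrosynthesis: the 4'-O-silyl and 5-O-methyl groups are put back, the C4 carbonyl is traced to a C4 methyl ether and the C3 hydroxyl to a C3–B bond; ring C is then cut at O1–C2 and C3–C4.
- Enabling feature: ring C is a pyran fused to ring A in which O1, C8a, C4a and C4 make up an ortho-quinone methide of ring A, while C2 and C3, carrying aryl and oxygen trans to each other, are the two carbons of an (E)-alkene.
- Forward: rings A and B come from the starting materials. The ring A salicylaldehyde is built from 1,3-dimethoxybenzene (prenylation, C–H borylation/oxidation, ortho-formylation) and the ring B (E)-alkenylboronate from vanillin (silylation, boron–Wittig olefination).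
- Ring C is closed last, in one three-component [4+2] step from the aldehyde, trimethyl orthoformate and the alkenylboronate. C–B oxidation, C4 oxidation, 5-O-demethylation and desilylation follow.
- Stereochemistry: the trans C2/C3 relation copies the (E)-alkene geometry, the absolute configuration comes from a chiral scandium–pybox catalyst, the C3–O bond is made from C–B with retention, and the C4 stereocentre is erased on oxidation.

Key step: step 6

Assumption: one enantiomer of the ligand is taken to leave open the face of the scandium-bound heterodiene that leads to the (2S,3S) adduct; that enantiomer is chosen by trial.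

**Route**

Step 1
Reactants: 1 1,3-dimethoxybenzene
Product: 3 1,3-dimethoxy-2-(3-methylbut-2-en-1-yl)benzene, via 2-lithio-1,3-dimethoxybenzene 2 (not isolated)
Conditions: n-BuLi, THF, 0 °C → rt; then prenyl bromide, 0 °C → rt
Reagents that add atoms: prenyl bromide (1-bromo-3-methylbut-2-ene), CC(C)=CCBr; n-butyllithium, [Li]CCCC (lithium of 2 only)
Why: Directed ortho-metalation between the two methoxy groups, followed by SN2 alkylation of the aryllithium at the primary carbon of the allylic bromide.

Step 2
Reactants: 3 1,3-dimethoxy-2-(3-methylbut-2-en-1-yl)benzene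
Product: 5 3,5-dimethoxy-4-(3-methylbut-2-en-1-yl)phenol, via arylboronate 4 (not isolated)
Conditions: [Ir(OMe)(cod)]2 (1.5 mol %), 4,4'-di-tert-butyl-2,2'-bipyridine (3 mol %), B2pin2 (1 equiv), THF, 80 °C; then aq. H2O2, NaOH, 0 °C → rt
Reagents that add atoms: bis(pinacolato)diboron, CC1(C)OB(OC1(C)C)B1OC(C)(C)C(C)(C)O1 (boryl group of 4 only); hydrogen peroxide, OO
Why: Iridium-catalysed C–H borylation is sterically controlled and C5 is the only ring position without an ortho substituent, and alkaline peroxide oxidation of the arylboronate should give the phenol while sparing the trisubstituted alkene.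

Step 3
Reactants: 5 3,5-dimethoxy-4-(3-methylbut-2-en-1-yl)phenol
Product: 6 6-hydroxy-2,4-dimethoxy-3-(3-methylbut-2-en-1-yl)benzaldehyde
Conditions: MgCl2, Et3N, (CH2O)n, MeCN, reflux; dilute aq. HCl work-up
Reagents that add atoms: paraformaldehyde (as formaldehyde), C=O
Why: Casnati–Skattebøl ortho-formylation: the magnesium phenoxide delivers formaldehyde to the ortho position only, the two ortho positions are equivalent and the para position is blocked, and a second formaldehyde oxidises the benzylic alkoxide to the aldehyde.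

Step 4
Reactants: 7 vanillin
Product: 8 3-methoxy-4-(triisopropylsilyloxy)benzaldehyde
Conditions: TIPSCl, imidazole, DMF, rt
Reagents that add atoms: triisopropylsilyl chloride, CC(C)[Si](Cl)(C(C)C)C(C)C
Why: Silylation of the phenol; the triisopropylsilyl ether is chosen because it should withstand the lithium amide, the Lewis acids and the perborate used later and still fall to fluoride.

Step 5
Reactants: 8 3-methoxy-4-(triisopropylsilyloxy)benzaldehyde
Product: 9 (E)-2-{2-[3-methoxy-4-(triisopropylsilyloxy)phenyl]ethenyl}-4,4,5,5-tetramethyl-1,3,2-dioxaborolane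
Conditions: CH2(Bpin)2, lithium 2,2,6,6-tetramethylpiperidide (LiTMP), THF, 0 °C; then 8, −78 °C → rt; aq. NH4Cl work-up
Reagents that add atoms: bis(pinacolboryl)methane, CC1(C)OB(CB2OC(C)(C)C(C)(C)O2)OC1(C)C
Why: Boron–Wittig olefination: the lithiated geminal bis(boronate) adds to the aldehyde and syn-elimination of the boron–oxygen pair should give the (E)-alkenylboronate, the hindered amide base leaving the aryl silyl ether intact.

Step 6
Reactants: 6 6-hydroxy-2,4-dimethoxy-3-(3-methylbut-2-en-1-yl)benzaldehyde; 10 trimethyl orthoformate (2 equiv); 9 (E)-2-{2-[3-methoxy-4-(triisopropylsilyloxy)phenyl]ethenyl}-4,4,5,5-tetramethyl-1,3,2-dioxaborolane (1.5 equiv)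
Product: 13 (2S,3S,4S)-4,5,7-trimethoxy-2-[3-methoxy-4-(triisopropylsilyloxy)phenyl]-6-(3-methylbut-2-en-1-yl)-3-(4,4,5,5-tetramethyl-1,3,2-dioxaborolan-2-yl)chromane, via dimethyl acetal 11 (not isolated), via 4-methoxy ortho-quinone methide 12 (not isolated)
Conditions: Sc(OTf)3 (10 mol %), 2,6-bis(4-phenyl-4,5-dihydrooxazol-2-yl)pyridine (Ph-pybox, 12 mol %, enantiomer that gives the drawn configuration), 4 Å molecular sieves, CH2Cl2, −40 → −20 °C; Et3N quench
Reagents that add atoms: none
Why: Proposed new method: Sc(OTf)3 turns 6 and 10 into acetal 11 and ionises it to the scandium-bound oxocarbenium–phenoxide 12; the boron-bearing carbon of 9 attacks the methide carbon (C3–C4) while the phenoxide oxygen closes on the aryl-bearing carbon (O1–C2) in an asynchronous, suprafacial inverse-demand hetero-Diels–Alder addition. The closest known reaction type is the Lewis acid three-component union of salicylaldehydes, orthoformates and styrenes to 4-alkoxyflavans; an alkenylboronate as the 2π partner and enantiocontrol by a chiral scandium–pybox complex have not been shown. Ring C closes as the six-membered ring of a [4+2] cycloaddition, with C–O closure following C–C bond formation. C2 and C3 should come out trans because the (E)-geometry of 9 is carried over suprafacially, their absolute sense is set by the endo/exo orientation together with the pybox ligand, which leaves one face of the scandium-bound planar heterodiene open, and C4 (drawn 4S, the 2,4-cis epimer) does not matter because it becomes the carbonyl carbon. Regioselectivity is secured by the positive charge building up at the carbon that is benzylic to the para-siloxyaryl ring and β to boron. Chemoselectivity over the prenyl alkene is secured by the higher nucleophilicity of the conjugated, donor-substituted styrenyl alkene used in excess, and the weakly Lewis acidic pinacol ester, the low temperature and the amine quench guard against loss of boron from the adduct.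

Step 7
Reactants: 13 (2S,3S,4S)-4,5,7-trimethoxy-2-[3-methoxy-4-(triisopropylsilyloxy)phenyl]-6-(3-methylbut-2-en-1-yl)-3-(4,4,5,5-tetramethyl-1,3,2-dioxaborolan-2-yl)chromane
Product: 14 (2R,3S,4R)-4,5,7-trimethoxy-2-[3-methoxy-4-(triisopropylsilyloxy)phenyl]-6-(3-methylbut-2-en-1-yl)chroman-3-ol
Conditions: NaBO3·4H2O, THF/H2O, 0 °C → rt
Reagents that add atoms: sodium perborate, [Na+].[O-]OB=O
Why: Organoborane oxidation: peroxide adds to boron and C3 migrates to oxygen with retention, so the hydroxyl takes the place of boron trans to the C2 aryl group (the descriptors change only because the priorities change), and the mild perborate should spare the silyl ether and the alkene.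

Step 8
Reactants: 14 (2R,3S,4R)-4,5,7-trimethoxy-2-[3-methoxy-4-(triisopropylsilyloxy)phenyl]-6-(3-methylbut-2-en-1-yl)chroman-3-ol
Product: 15 (2R,3R)-3-hydroxy-5,7-dimethoxy-2-[3-methoxy-4-(triisopropylsilyloxy)phenyl]-6-(3-methylbut-2-en-1-yl)chroman-4-one
Conditions: DDQ (1.5 equiv), CH2Cl2/pH 7 phosphate buffer, 0 °C → rt
Reagents that add atoms: water, O
Why: DDQ oxidation of a benzylic ether: hydride is abstracted from C4–H, which is benzylic to the trioxygenated ring A and α to the methoxy group as in a p-methoxybenzyl ether, and hydrolysis should then give the ketone without touching C2 or C3.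

Step 9
Reactants: 15 (2R,3R)-3-hydroxy-5,7-dimethoxy-2-[3-methoxy-4-(triisopropylsilyloxy)phenyl]-6-(3-methylbut-2-en-1-yl)chroman-4-one
Product: 16 (2R,3R)-3,5-dihydroxy-7-methoxy-2-[3-methoxy-4-(triisopropylsilyloxy)phenyl]-6-(3-methylbut-2-en-1-yl)chroman-4-one
Conditions: MgI2·OEt2 (3 equiv), toluene/Et2O, 70 °C; then dilute aq. HCl
Reagents that add atoms: none
Why: Chelation-controlled ether cleavage: magnesium bridges the C4 carbonyl and the peri 5-methoxy oxygen and iodide removes that methyl group by SN2, leaving the 7- and 3'-methyl ethers, which cannot chelate.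

Step 10
Reactants: 16 (2R,3R)-3,5-dihydroxy-7-methoxy-2-[3-methoxy-4-(triisopropylsilyloxy)phenyl]-6-(3-methylbut-2-en-1-yl)chroman-4-one
Product: 17 (2R,3R)-3,5-dihydroxy-2-(4-hydroxy-3-methoxyphenyl)-7-methoxy-6-(3-methylbut-2-en-1-yl)chroman-4-one
Conditions: TBAF, AcOH, THF, 0 °C
Reagents that add atoms: none
Why: Fluoride-mediated cleavage of the aryl silyl ether, buffered with acetic acid so that the base-sensitive trans-dihydroflavonol is neither epimerised nor ring-opened.

**Compound list**

1 | 1,3-dimethoxybenzene | COc1cccc(OC)c1 | starting material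
2 | 2-lithio-1,3-dimethoxybenzene (not isolated) | [Li]c1c(OC)cccc1OC | intermediate
3 | 1,3-dimethoxy-2-(3-methylbut-2-en-1-yl)benzene | COc1cccc(OC)c1CC=C(C)C | intermediate
4 | 2-[3,5-dimethoxy-4-(3-methylbut-2-en-1-yl)phenyl]-4,4,5,5-tetramethyl-1,3,2-dioxaborolane (not isolated) | COc1cc(B2OC(C)(C)C(C)(C)O2)cc(OC)c1CC=C(C)C | intermediate
5 | 3,5-dimethoxy-4-(3-methylbut-2-en-1-yl)phenol | COc1cc(O)cc(OC)c1CC=C(C)C | intermediate
6 | 6-hydroxy-2,4-dimethoxy-3-(3-methylbut-2-en-1-yl)benzaldehyde | O=Cc1c(O)cc(OC)c(CC=C(C)C)c1OC | intermediate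
7 | vanillin | COc1cc(C=O)ccc1O | starting material
8 | 3-methoxy-4-(triisopropylsilyloxy)benzaldehyde | COc1cc(C=O)ccc1O[Si](C(C)C)(C(C)C)C(C)C | intermediate
9 | (E)-2-{2-[3-methoxy-4-(triisopropylsilyloxy)phenyl]ethenyl}-4,4,5,5-tetramethyl-1,3,2-dioxaborolane | COc1cc(/C=C/B2OC(C)(C)C(C)(C)O2)ccc1O[Si](C(C)C)(C(C)C)C(C)C | intermediate
10 | trimethyl orthoformate | COC(OC)OC | starting material
11 | 2-(dimethoxymethyl)-3,5-dimethoxy-4-(3-methylbut-2-en-1-yl)phenol (not isolated) | COC(OC)c1c(O)cc(OC)c(CC=C(C)C)c1OC | intermediate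
12 | 3,5-dimethoxy-6-(methoxymethylidene)-4-(3-methylbut-2-en-1-yl)cyclohexa-2,4-dien-1-one, the 4-methoxy ortho-quinone methide (not isolated; methide geometry not fixed, since the oxocarbenium–phenoxide form rotates about the aryl–CH bond) | COC=C1C(=O)C=C(OC)C(CC=C(C)C)=C1OC | intermediate
13 | (2S,3S,4S)-4,5,7-trimethoxy-2-[3-methoxy-4-(triisopropylsilyloxy)phenyl]-6-(3-methylbut-2-en-1-yl)-3-(4,4,5,5-tetramethyl-1,3,2-dioxaborolan-2-yl)chromane (2,3-trans, 3,4-trans) | COc1cc([C@H]2Oc3cc(OC)c(CC=C(C)C)c(OC)c3[C@@H](OC)[C@@H]2B2OC(C)(C)C(C)(C)O2)ccc1O[Si](C(C)C)(C(C)C)C(C)C | intermediate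
14 | (2R,3S,4R)-4,5,7-trimethoxy-2-[3-methoxy-4-(triisopropylsilyloxy)phenyl]-6-(3-methylbut-2-en-1-yl)chroman-3-ol | COc1cc([C@H]2Oc3cc(OC)c(CC=C(C)C)c(OC)c3[C@@H](OC)[C@@H]2O)ccc1O[Si](C(C)C)(C(C)C)C(C)C | intermediate
15 | (2R,3R)-3-hydroxy-5,7-dimethoxy-2-[3-methoxy-4-(triisopropylsilyloxy)phenyl]-6-(3-methylbut-2-en-1-yl)chroman-4-one | COc1cc([C@H]2Oc3cc(OC)c(CC=C(C)C)c(OC)c3C(=O)[C@@H]2O)ccc1O[Si](C(C)C)(C(C)C)C(C)C | intermediate
16 | (2R,3R)-3,5-dihydroxy-7-methoxy-2-[3-methoxy-4-(triisopropylsilyloxy)phenyl]-6-(3-methylbut-2-en-1-yl)chroman-4-one | COc1cc([C@H]2Oc3cc(OC)c(CC=C(C)C)c(O)c3C(=O)[C@@H]2O)ccc1O[Si](C(C)C)(C(C)C)C(C)C | intermediate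
17 | (2R,3R)-3,5-dihydroxy-2-(4-hydroxy-3-methoxyphenyl)-7-methoxy-6-(3-methylbut-2-en-1-yl)chroman-4-one | COc1cc([C@H]2Oc3cc(OC)c(CC=C(C)C)c(O)c3C(=O)[C@@H]2O)ccc1O | target

**Step count**

Total: 10 steps. Longest linear sequence: 8 steps (steps 1–3 and 6–10, from 1,3-dimethoxybenzene); the ring B branch (steps 4 and 5) has 2 steps.

**Steps most likely to fail**

Step 6 (proposed new method). Three processes may defeat it:
- the β-boryl benzylic cation may lose boron (alkenyl transfer and later flav-3-ene formation) instead of closing ring C;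
- the chiral catalyst may discriminate poorly between the two faces of the heterodiene;
- the prenyl alkene may add in place of the styrenyl alkene.

Fallback by known chemistry, setting out from 6 and using 8, returning at 15:
- The phenol of 6 is protected (MOMCl, i-Pr2NEt, CH2Cl2) to give 2,4-dimethoxy-6-(methoxymethoxy)-3-(3-methylbut-2-en-1-yl)benzaldehyde F1.
- MeMgBr in THF gives 1-[2,4-dimethoxy-6-(methoxymethoxy)-3-(3-methylbut-2-en-1-yl)phenyl]ethan-1-ol F2, and Dess–Martin oxidation gives the acetophenone 1-[2,4-dimethoxy-6-(methoxymethoxy)-3-(3-methylbut-2-en-1-yl)phenyl]ethan-1-one F3.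
- Claisen–Schmidt condensation of F3 with 8 under aprotic conditions that spare the silyl ether (LiN(SiMe3)2, THF, −78 °C → rt) gives the (E)-chalcone F4.
- Juliá–Colonna epoxidation (poly-L-leucine, urea–H2O2, DBU, THF), which attacks only the enone and not the prenyl alkene, is chosen to give the (2R,3S)-epoxy ketone F5.
- Dilute methanolic HCl removes the methoxymethyl group and the freed phenol opens the epoxide at the benzylic carbon with inversion, giving the trans-dihydroflavonol 15, from which steps 9 and 10 follow.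

Step 8. Hydride abstraction may occur at the doubly activated prenyl methylene or at C2–H instead of C4–H, or may stall if the C4–H bond is poorly aligned with the ring A π system. Fallback, setting out from 14 and returning at 15: solvolysis of the C4 methyl ether in dilute aqueous acid at high dilution (pyridinium p-toluenesulfonate, THF/H2O) gives (2R,3S)-5,7-dimethoxy-2-[3-methoxy-4-(triisopropylsilyloxy)phenyl]-6-(3-methylbut-2-en-1-yl)chromane-3,4-diol F6 as C4 epimers. Activated MnO2 in CH2Cl2 then oxidises only the benzylic C4 hydroxyl, giving 15.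

Step 2. The prenyl alkene may be hydroborated or isomerised by pinacolborane and iridium hydride species during the C–H borylation. Fallback, setting out from 1 and returning at 5, in which the oxygen is installed before the alkene:
- 1 is borylated and oxidised under the conditions of step 2 through 2-(3,5-dimethoxyphenyl)-4,4,5,5-tetramethyl-1,3,2-dioxaborolane F7 to 3,5-dimethoxyphenol F8.
- TIPSCl and imidazole give (3,5-dimethoxyphenoxy)triisopropylsilane F9.
- n-BuLi in THF metalates between the two methoxy groups, the bulky silyloxy group blocking its own ortho positions, to give [2,6-dimethoxy-4-(triisopropylsilyloxy)phenyl]lithium F10.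
- Prenyl bromide alkylates F10 to [3,5-dimethoxy-4-(3-methylbut-2-en-1-yl)phenoxy]triisopropylsilane F11, and TBAF in THF releases phenol 5.

**Further compounds**

F1 | step 6 | 2,4-dimethoxy-6-(methoxymethoxy)-3-(3-methylbut-2-en-1-yl)benzaldehyde | O=Cc1c(OCOC)cc(OC)c(CC=C(C)C)c1OC
F2 | step 6 | 1-[2,4-dimethoxy-6-(methoxymethoxy)-3-(3-methylbut-2-en-1-yl)phenyl]ethan-1-ol (racemic) | CC(O)c1c(OCOC)cc(OC)c(CC=C(C)C)c1OC
F3 | step 6 | 1-[2,4-dimethoxy-6-(methoxymethoxy)-3-(3-methylbut-2-en-1-yl)phenyl]ethan-1-one | CC(=O)c1c(OCOC)cc(OC)c(CC=C(C)C)c1OC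
F4 | step 6 | (E)-1-[2,4-dimethoxy-6-(methoxymethoxy)-3-(3-methylbut-2-en-1-yl)phenyl]-3-[3-methoxy-4-(triisopropylsilyloxy)phenyl]prop-2-en-1-one | COc1cc(/C=C/C(=O)c2c(OCOC)cc(OC)c(CC=C(C)C)c2OC)ccc1O[Si](C(C)C)(C(C)C)C(C)C
F5 | step 6 | [2,4-dimethoxy-6-(methoxymethoxy)-3-(3-methylbut-2-en-1-yl)phenyl]{(2R,3S)-3-[3-methoxy-4-(triisopropylsilyloxy)phenyl]oxiran-2-yl}methanone | COc1cc([C@@H]2O[C@H]2C(=O)c3c(OCOC)cc(OC)c(CC=C(C)C)c3OC)ccc1O[Si](C(C)C)(C(C)C)C(C)C
F6 | step 8 | (2R,3S)-5,7-dimethoxy-2-[3-methoxy-4-(triisopropylsilyloxy)phenyl]-6-(3-methylbut-2-en-1-yl)chromane-3,4-diol (C4 epimers) | COc1cc([C@H]2Oc3cc(OC)c(CC=C(C)C)c(OC)c3C(O)[C@@H]2O)ccc1O[Si](C(C)C)(C(C)C)C(C)C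
F7 | step 2 | 2-(3,5-dimethoxyphenyl)-4,4,5,5-tetramethyl-1,3,2-dioxaborolane | COc1cc(OC)cc(B2OC(C)(C)C(C)(C)O2)c1
F8 | step 2 | 3,5-dimethoxyphenol | COc1cc(O)cc(OC)c1
F9 | step 2 | (3,5-dimethoxyphenoxy)triisopropylsilane | COc1cc(OC)cc(O[Si](C(C)C)(C(C)C)C(C)C)c1
F10 | step 2 | [2,6-dimethoxy-4-(triisopropylsilyloxy)phenyl]lithium | [Li]c1c(OC)cc(O[Si](C(C)C)(C(C)C)C(C)C)cc1OC
F11 | step 2 | [3,5-dimethoxy-4-(3-methylbut-2-en-1-yl)phenoxy]triisopropylsilane | COc1cc(O[Si](C(C)C)(C(C)C)C(C)C)cc(OC)c1CC=C(C)C
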